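The bicyclic lactone–ketal is the methyl pseudo-ester of a δ-keto acid; opening the ketal C–O bond uncovers a cyclohept-2-ene-1,4-dione bearing an ester. Everything rests on a (4+3) annulation of this seven-membered carbocycle, which exploits its ene-1,4-dicarbonyl array: the CH between the two carbonyl groups is joined to the benzylic carbon, and the vinylic CH to the future ketal carbon. In one operation a chiral primary amine guides the Michael addition of a β-keto ester to an α-methylcinnamaldehyde, and a carbene catalyst then converts the aldehyde into an acyl anion that closes the ring by addition–elimination on a β-methoxy enone. The precursors are an open-chain vinylogous ester and an enal.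

Key step: step 6

Assumption (chemistry): the quinine-derived primary amine is taken to give the (R) benzylic centre; if the opposite sense is found, its quinidine-derived pseudoenantiomer is used instead.

Step 1
Reactants: 1 3,4,5-trimethoxybenzaldehyde; 2 propanal
Product: 3 (2E)-2-methyl-3-(3,4,5-trimethoxyphenyl)prop-2-enal
Conditions: 2 added slowly, NaOH (0.3 equiv), MeOH/H2O, 0 °C to rt
Reagents that add atoms: none
Why: Crossed aldol condensation (Claisen–Schmidt) of the non-enolisable aryl aldehyde with the propanal enolate; dehydration should give the conjugated (E)-enal with the aryl group trans to the formyl group.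

Step 2
Reactants: 4 methyl pent-4-enoate; 5 methyl formate
Product: 6 methyl 2-formylpent-4-enoate (racemic; largely its hydroxymethylidene enol)
Conditions: NaH, HCO2Me (excess), THF, 0 °C to rt; aq. HCl
Reagents that add atoms: methyl formate, COC=O
Why: Crossed Claisen condensation (α-formylation of the ester enolate), driven forward by formation of the sodium enolate of the β-formyl ester.

Step 3
Reactants: 6 methyl 2-formylpent-4-enoate; 7 dimethyl sulfate
Product: 8 methyl (2E)-2-(methoxymethylidene)pent-4-enoate
Conditions: Me2SO4, K2CO3, DMF, rt
Reagents that add atoms: dimethyl sulfate, COS(=O)(=O)OC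
Why: O-alkylation of the enolate of the formyl ester should give the β-methoxyacrylate, the (E)-isomer (methoxy trans to the ester) being the more stable one.

Step 4
Reactants: 8 methyl (2E)-2-(methoxymethylidene)pent-4-enoate
Product: 9 (2E)-2-(methoxymethylidene)pent-4-enoic acid
Conditions: LiOH, THF/MeOH/H2O, 40 °C; aq. HCl to pH 3
Reagents that add atoms: lithium hydroxide, [Li+].[OH-]
Why: Saponification of the methyl ester; the β-methoxyacrylate is a vinylogous carbonate and should survive aqueous hydroxide.

Step 5
Reactants: 9 (2E)-2-(methoxymethylidene)pent-4-enoic acid; 10 1,1'-carbonyldiimidazole; 11 3-tert-butoxy-3-oxopropanoic acid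
Product: 14 tert-butyl (4E)-4-(methoxymethylidene)-3-oxohept-6-enoate, via acyl imidazolide 12 (not isolated), via acylmalonic acid 13 (not isolated)
Conditions: CDI, THF, rt; then 11, MgCl2, Et3N, MeCN, rt to 40 °C; aq. HCl
Reagents that add atoms: 3-tert-butoxy-3-oxopropanoic acid, OC(=O)CC(=O)OC(C)(C)C
Why: Masamune–Brooks β-keto ester synthesis: the acyl imidazolide C-acylates the magnesium enolate of the malonate half-ester and the acylmalonic acid loses CO2 on acidification.

Step 6
Reactants: 3 (2E)-2-methyl-3-(3,4,5-trimethoxyphenyl)prop-2-enal; 14 tert-butyl (4E)-4-(methoxymethylidene)-3-oxohept-6-enoate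
Product: 16 tert-butyl (7R)-6-methyl-2,5-dioxo-3-(prop-2-en-1-yl)-7-(3,4,5-trimethoxyphenyl)cyclohept-3-ene-1-carboxylate (epimers at C-1 and C-6), via Michael adduct 15 (not isolated)
Conditions: 9-amino-9-deoxy-epi-quinine (20 mol %), TFA (30 mol %), toluene, rt; then pentafluorophenyl bicyclic triazolium tetrafluoroborate (20 mol %), NaOAc (50 mol %), 50 °C, same flask
Reagents that add atoms: none
Why: Proposed new method: the primary amine forms an iminium ion with enal 3, the enol carbon of 14 adds to its β-carbon (Michael addition) to give 15, the carbene then adds to the freed aldehyde and the resulting Breslow intermediate (acyl anion equivalent) attacks the methoxy-bearing β-carbon of the vinylogous ester (Stetter addition), after which E1cB loss of methoxide restores the C=C bond and the carbene is released. The closest known chemistry is the amine/carbene multicatalytic Michael–benzoin cascade of 1,3-dicarbonyl compounds with enals and the intramolecular Stetter reaction; untested are the addition–elimination on a β-alkoxy enone and the seven-membered closure. The one new ring, the cycloheptene, closes 7-endo-trig at the enone β-carbon. The benzylic centre is set by the catalyst, whose ion-paired iminium ion exposes one face of the enal, while the two flanking CH centres are enolisable and are left as mixtures. The step needs conjugate rather than carbonyl attack of the acyl anion: the ketone is deactivated as a vinylogous ester, a competing benzoin adduct can revert, and loss of methoxide makes the conjugate path irreversible.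

Step 7
Reactants: 16 tert-butyl (7R)-6-methyl-2,5-dioxo-3-(prop-2-en-1-yl)-7-(3,4,5-trimethoxyphenyl)cyclohept-3-ene-1-carboxylate; 17 methoxytrimethylsilane
Product: 18 (1R,5S,8R,9R)-5-methoxy-9-methyl-3-(prop-2-en-1-yl)-8-(3,4,5-trimethoxyphenyl)-6-oxabicyclo[3.2.2]non-3-ene-2,7-dione (CNP0298078.1)
Conditions: MeOTMS (3 equiv), TMSOTf (10 mol %), CH2Cl2, −78 to 0 °C
Reagents that add atoms: methoxytrimethylsilane, CO[Si](C)(C)C
Why: Noyori-type silyl triflate ketalisation interrupted by the neighbouring ester: the methoxy oxocarbenium ion at the ring ketone that lies 1,5 to the carboxyl carbon should be captured 6-exo by the tert-butyl ester carbonyl oxygen with loss of isobutene, which fixes the ketal and bridgehead centres by the bridge geometry, while the two flanking centres, enolisable until closure, should settle with the aryl group on the face of the lactone bridge and the methyl group trans to it.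

Compound list
1 | 3,4,5-trimethoxybenzaldehyde | O=Cc1cc(OC)c(OC)c(OC)c1 | starting material
2 | propanal | CCC=O | starting material
3 | (2E)-2-methyl-3-(3,4,5-trimethoxyphenyl)prop-2-enal | O=C/C(C)=C/c1cc(OC)c(OC)c(OC)c1 | intermediate
4 | methyl pent-4-enoate | C=CCCC(=O)OC | starting material
5 | methyl formate | COC=O | starting material
6 | methyl 2-formylpent-4-enoate (racemic; largely the hydroxymethylidene enol) | C=CCC(C=O)C(=O)OC | intermediate
7 | dimethyl sulfate | COS(=O)(=O)OC | starting material
8 | methyl (2E)-2-(methoxymethylidene)pent-4-enoate | CO/C=C(/C(=O)OC)CC=C | intermediate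
9 | (2E)-2-(methoxymethylidene)pent-4-enoic acid | CO/C=C(/C(=O)O)CC=C | intermediate
10 | 1,1'-carbonyldiimidazole | O=C(n1ccnc1)n1ccnc1 | starting material
11 | 3-tert-butoxy-3-oxopropanoic acid (mono-tert-butyl malonate) | OC(=O)CC(=O)OC(C)(C)C | starting material
12 | (2E)-1-(imidazol-1-yl)-2-(methoxymethylidene)pent-4-en-1-one | CO/C=C(/C(=O)n1ccnc1)CC=C | intermediate
13 | 3-tert-butoxy-2-[(2E)-2-(methoxymethylidene)pent-4-enoyl]-3-oxopropanoic acid (racemic; present as its magnesium chelate) | CO/C=C(/C(=O)C(C(=O)O)C(=O)OC(C)(C)C)CC=C | intermediate
14 | tert-butyl (4E)-4-(methoxymethylidene)-3-oxohept-6-enoate | CO/C=C(/C(=O)CC(=O)OC(C)(C)C)CC=C | intermediate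
15 | tert-butyl (4E)-4-(methoxymethylidene)-2-[(1R)-2-methyl-3-oxo-1-(3,4,5-trimethoxyphenyl)propyl]-3-oxohept-6-enoate (epimers at the two enolisable CH centres) | CO/C=C(/C(=O)C(C(=O)OC(C)(C)C)[C@H](c1cc(OC)c(OC)c(OC)c1)C(C)C=O)CC=C | intermediate
16 | tert-butyl (7R)-6-methyl-2,5-dioxo-3-(prop-2-en-1-yl)-7-(3,4,5-trimethoxyphenyl)cyclohept-3-ene-1-carboxylate (epimers at C-1 and C-6) | C=CCC1=CC(=O)C(C)[C@@H](c2cc(OC)c(OC)c(OC)c2)C(C(=O)OC(C)(C)C)C1=O | intermediate
17 | methoxytrimethylsilane | CO[Si](C)(C)C | starting material
18 | (1R,5S,8R,9R)-5-methoxy-9-methyl-3-(prop-2-en-1-yl)-8-(3,4,5-trimethoxyphenyl)-6-oxabicyclo[3.2.2]non-3-ene-2,7-dione; aryl on the face of the lactone bridge, methyl trans to it | C=CCC1=C[C@@]2(OC)OC(=O)[C@@H](C1=O)[C@H](c1cc(OC)c(OC)c(OC)c1)[C@H]2C | target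

Total step count: 7. Longest linear sequence: 6 steps (steps 2 to 7, from methyl pent-4-enoate).

Steps most likely to fail

Step 6 (carries the new-method label). The acyl anion equivalent may add to the ketone instead of the β-carbon, or may not form because reversible hemiacetal formation holds the aldehyde back. The amine may also displace methoxide from the vinylogous ester, and facial selectivity with the α-branched enal may be modest. The fallback uses known chemistry and sets out from 3 and 14. The amine-catalysed Michael addition is run alone and adduct 15 is isolated. SmI2 (THF, HMPA, −78 °C) then effects a ketyl–olefin cyclisation: the ketyl radical adds 7-endo to the β-carbon of the vinylogous ester and the samarium enolate loses methoxide. This should give the γ-hydroxy enone tert-butyl (7R)-5-hydroxy-6-methyl-2-oxo-3-(prop-2-en-1-yl)-7-(3,4,5-trimethoxyphenyl)cyclohept-3-ene-1-carboxylate F1. Dess–Martin periodinane oxidises it to 16, where the route is rejoined.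

Step 7. The lactone may close on the face away from the aryl group, the other ketone may be ketalised without closure, or the carboxyl group may be lost after ester cleavage. The fallback sets out from 16. TFA in CH2Cl2 at 0 °C removes the tert-butyl group, and the δ-keto acid closes reversibly, under thermodynamic control, to its ring tautomer. This is the hydroxy lactone (1R,5S,8R,9R)-5-hydroxy-9-methyl-3-(prop-2-en-1-yl)-8-(3,4,5-trimethoxyphenyl)-6-oxabicyclo[3.2.2]non-3-ene-2,7-dione F2. O-methylation of its hemiketal hydroxyl with MeI and Ag2O comes back to the route at 18.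

Step 5. C-acylation may be slow because the imidazolide is deactivated as a vinylogous carbamate-type acyl donor, and the malonate enolate may instead displace methoxide by conjugate addition–elimination. The fallback sets out from 9. Oxalyl chloride with catalytic DMF gives the acid chloride (2E)-2-(methoxymethylidene)pent-4-enoyl chloride F3. This acylates Meldrum's acid (pyridine, CH2Cl2, 0 °C) to give 5-[(2E)-1-hydroxy-2-(methoxymethylidene)pent-4-en-1-ylidene]-2,2-dimethyl-1,3-dioxane-4,6-dione F4. Heating F4 with tert-butanol in toluene at 80 °C comes back to the route at 14.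

Further compounds
F1 | step 6 | tert-butyl (7R)-5-hydroxy-6-methyl-2-oxo-3-(prop-2-en-1-yl)-7-(3,4,5-trimethoxyphenyl)cyclohept-3-ene-1-carboxylate | C=CCC1=CC(O)C(C)[C@@H](c2cc(OC)c(OC)c(OC)c2)C(C(=O)OC(C)(C)C)C1=O
F2 | step 7 | (1R,5S,8R,9R)-5-hydroxy-9-methyl-3-(prop-2-en-1-yl)-8-(3,4,5-trimethoxyphenyl)-6-oxabicyclo[3.2.2]non-3-ene-2,7-dione | C=CCC1=C[C@@]2(O)OC(=O)[C@@H](C1=O)[C@H](c1cc(OC)c(OC)c(OC)c1)[C@H]2C
F3 | step 5 | (2E)-2-(methoxymethylidene)pent-4-enoyl chloride | CO/C=C(/C(Cl)=O)CC=C
F4 | step 5 | 5-[(2E)-1-hydroxy-2-(methoxymethylidene)pent-4-en-1-ylidene]-2,2-dimethyl-1,3-dioxane-4,6-dione | CO/C=C(/C(O)=C1C(=O)OC(C)(C)OC1=O)CC=C
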